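**Retrosynthetic overview**

1. The arene goes on last: the aryl–CH2 bond is cut back to a neopentyl primary alcohol and a bought bromo-hydroxybenzoate (deoxygenative C(sp3)–C(sp2) coupling), instead of benzylating a Wieland–Miescher-type decalone enolate.
2. The exocyclic methylene comes from a ring A ketone (Wittig). The angular methyl and the cis ring fusion come from a dissolving-metal reductive methylation of a ring A enone, which also turns the formyl group into the CH2OH handle.
3. Key step: a catalytic enantioselective endo Diels–Alder reaction of tiglic aldehyde with an achiral 2-vinylcyclohexenone ketal. It builds ring B and sets the quaternary carbon and its two neighbouring stereocentres at once.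
4. Ring order: ring A is bought (cyclohexenone), ring B is made by the cycloaddition, the arene is bought.

Assumption 1: the target is taken exactly as drawn, (1R,2S,4aS,8aR), i.e. the cis-fused decalin with the ring-fusion hydrogen and all three methyl groups on one face and the arylmethyl group on the other.

Assumption 2: the oxazaborolidinium catalyst derived from (S)-diphenylprolinol is taken to expose the Re face at C2 of an α-substituted enal (usual formyl C–H···O, s-trans model), so the (R)-catalyst is used to reach the Si face needed here.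

**Route**

Step 1
Reactants: 1 cyclohex-2-en-1-one
Product: 3 2-bromocyclohex-2-en-1-one, via 2,3-dibromocyclohexan-1-one 2 (not isolated)
Conditions: Br2, CH2Cl2, 0 °C; then Et3N, 0 °C to rt
Reagents that add atoms: bromine, BrBr
Why: Bromine adds across the enone double bond and triethylamine then removes the acidic α-proton with loss of the β-bromide (bromination–dehydrobromination, addition then E1cB elimination), leaving the achiral 2-bromo enone.

Step 2
Reactants: 3 2-bromocyclohex-2-en-1-one
Product: 4 6-bromo-1,4-dioxaspiro[4.5]dec-6-ene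
Conditions: HOCH2CH2OH, p-TsOH (cat.), benzene, reflux, Dean–Stark
Reagents that add atoms: ethane-1,2-diol, OCCO
Why: Acid-catalysed ketalisation driven by azeotropic removal of water, in which the α-bromine keeps the double bond in place, gives an achiral masked enone.

Step 3
Reactants: 4 6-bromo-1,4-dioxaspiro[4.5]dec-6-ene
Product: 5 6-ethenyl-1,4-dioxaspiro[4.5]dec-6-ene
Conditions: Bu3SnCH=CH2, Pd(PPh3)4 (5 mol %), toluene, 100 °C
Reagents that add atoms: tributyl(ethenyl)stannane, C=C[Sn](CCCC)(CCCC)CCCC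
Why: Stille cross-coupling (oxidative addition of the alkenyl bromide to zerovalent palladium, transmetalation from tin, reductive elimination) gives the 1-vinylcyclohexene diene without touching the ketal.

Step 4
Reactants: 5 6-ethenyl-1,4-dioxaspiro[4.5]dec-6-ene; 6 (E)-2-methylbut-2-enal (tiglic aldehyde)
Product: 8 (1R,2S,8aR)-1,2-dimethyl-5-oxo-1,2,3,5,6,7,8,8a-octahydronaphthalene-1-carbaldehyde, via spiro-ketal cycloadduct 7 (not isolated)
Conditions: (R)-3,3-diphenyl-1-(2-methylphenyl)tetrahydro-1H,3H-pyrrolo[1,2-c][1,3,2]oxazaborole (20 mol %), HN(SO2CF3)2 (18 mol %), CH2Cl2, −78 to −40 °C; then 1 M HCl, THF, rt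
Reagents that add atoms: water, O
Why: In this oxazaborolidinium-catalysed enantioselective Diels–Alder reaction the boron-bound s-trans enal is attacked on its C2 Si face, the unsubstituted vinyl terminus bonds to the β-carbon (ortho regiochemistry) and the formyl group sits endo, so the E geometry of 6 puts the two methyls cis and the endo mode puts the formyl group cis to the ring A carbon at the ring fusion (quaternary carbon, its methyl-bearing neighbour and the ring-fusion CH all set here), after which aqueous acid unmasks the conjugated enone.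

Step 5
Reactants: 8 (1R,2S,8aR)-1,2-dimethyl-5-oxo-1,2,3,5,6,7,8,8a-octahydronaphthalene-1-carbaldehyde
Product: 10 (4aR,5R,6S,8aS)-5-(hydroxymethyl)-5,6,8a-trimethyloctahydronaphthalen-1(2H)-one, via dilithium enolate alkoxide 9 (not isolated)
Conditions: Li (4.5 equiv), t-BuOH (2 equiv), NH3(l)/THF, −78 °C; then MeI, −78 to −33 °C; aq. NH4Cl
Reagents that add atoms: iodomethane, CI
Why: In this dissolving-metal (Birch-type) reductive alkylation lithium reduces the formyl group to the alkoxide and the enone to the regiodefined ring-fusion enolate, and MeI then alkylates the ring-fusion carbon on the face of the ring-fusion hydrogen, away from the axial oxidomethyl arm that sits 1,3-syn on the other face, which is also the normal cis-selective course of angular methylation of 1-decalone enolates.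

Step 6
Reactants: 10 (4aR,5R,6S,8aS)-5-(hydroxymethyl)-5,6,8a-trimethyloctahydronaphthalen-1(2H)-one
Product: 11 [(1R,2S,4aS,8aS)-1,2,4a-trimethyl-5-methylidenedecahydronaphthalen-1-yl]methanol
Conditions: Ph3PCH3Br (5 equiv), KOtBu (5 equiv), toluene, 90 °C
Reagents that add atoms: methyltriphenylphosphonium bromide, C[P+](c1ccccc1)(c1ccccc1)c1ccccc1.[Br-]
Why: Wittig methylenation with excess non-stabilised ylide in hot toluene converts the hindered ketone next to the quaternary carbon into the exocyclic alkene, the free alcohol costing only one equivalent of base and no stereocentre being touched (the change of the 8a descriptor is a priority change only).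

Step 7
Reactants: 12 methyl 3-bromo-4-hydroxybenzoate
Product: 13 methyl 3-bromo-4-[(2,2-dimethylpropanoyl)oxy]benzoate
Conditions: t-BuCOCl, Et3N, DMAP (cat.), CH2Cl2, 0 °C to rt
Reagents that add atoms: 2,2-dimethylpropanoyl chloride, CC(C)(C)C(=O)Cl
Why: DMAP-catalysed acylation masks the acidic, easily oxidised phenol as a base-labile ester that is small next to the bromide and inert to the photoredox conditions.

Step 8
Reactants: 11 [(1R,2S,4aS,8aS)-1,2,4a-trimethyl-5-methylidenedecahydronaphthalen-1-yl]methanol; 13 methyl 3-bromo-4-[(2,2-dimethylpropanoyl)oxy]benzoate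
Product: 15 methyl 4-[(2,2-dimethylpropanoyl)oxy]-3-{[(1R,2S,4aS,8aR)-1,2,4a-trimethyl-5-methylidenedecahydronaphthalen-1-yl]methyl}benzoate, via benzoxazoline ether adduct 14 (not isolated)
Conditions: 5,7-di-tert-butyl-3-phenyl-1,3-benzoxazol-3-ium tetrafluoroborate (1.2 equiv), pyridine (1.2 equiv), MTBE, rt; then 13 (1.5 equiv), NiBr2(dtbbpy) (5 mol %), [Ir(ppy)2(dtbbpy)]PF6 (1.5 mol %), quinuclidine (1.75 equiv), DMA, blue LEDs, rt (dtbbpy = 4,4'-di-tert-butyl-2,2'-bipyridine, ppy = 2-phenylpyridinato)
Reagents that add atoms: none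
Why: In this nickel/photoredox deoxygenative arylation the alcohol condenses with the benzoxazolium salt, photocatalytic oxidation and deprotonation of the adduct followed by β-scission release the primary neopentyl radical, and capture by the arylnickel bromide formed from 13 with reductive elimination forges the CH2–aryl bond at a carbon that is not stereogenic, so all four stereocentres are carried through unchanged.

Step 9
Reactants: 15 methyl 4-[(2,2-dimethylpropanoyl)oxy]-3-{[(1R,2S,4aS,8aR)-1,2,4a-trimethyl-5-methylidenedecahydronaphthalen-1-yl]methyl}benzoate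
Product: 16 methyl 4-hydroxy-3-{[(1R,2S,4aS,8aR)-1,2,4a-trimethyl-5-methylidenedecahydronaphthalen-1-yl]methyl}benzoate
Conditions: K2CO3 (1.5 equiv), MeOH, rt; aq. NH4Cl
Reagents that add atoms: none
Why: Base-mediated methanolysis (transesterification) cleaves the aryl pivalate, whose phenoxide is a far better leaving group than methoxide, while exchange at the methyl benzoate is degenerate in methanol and the acid-sensitive exocyclic alkene never sees acid.

**Compound list**

1 | cyclohex-2-en-1-one | O=C1C=CCCC1 | starting material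
2 | 2,3-dibromocyclohexan-1-one (mixture of stereoisomers) | O=C1CCCC(Br)C1Br | intermediate
3 | 2-bromocyclohex-2-en-1-one | O=C1CCCC=C1Br | intermediate
4 | 6-bromo-1,4-dioxaspiro[4.5]dec-6-ene | BrC1=CCCCC12OCCO2 | intermediate
5 | 6-ethenyl-1,4-dioxaspiro[4.5]dec-6-ene | C=CC1=CCCCC12OCCO2 | intermediate
6 | (E)-2-methylbut-2-enal (tiglic aldehyde) | C/C=C(C)/C=O | starting material
7 | (1'R,2'S,8a'R)-1',2'-dimethyl-2',3',6',7',8',8a'-hexahydro-1'H-spiro[[1,3]dioxolane-2,5'-naphthalene]-1'-carbaldehyde | C12(OCCO1)CCC[C@@H]3[C@](C)(C=O)[C@@H](C)CC=C23 | intermediate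
8 | (1R,2S,8aR)-1,2-dimethyl-5-oxo-1,2,3,5,6,7,8,8a-octahydronaphthalene-1-carbaldehyde | O=C1CCC[C@@H]2[C@](C)(C=O)[C@@H](C)CC=C12 | intermediate
9 | dilithium (4aR,5R,6S)-5,6-dimethyl-5-(oxidomethyl)-2,3,4,4a,5,6,7,8-octahydronaphthalen-1-olate | [Li+].[Li+].[O-]C1CCC[C@@H]2[C@](C)(C[O-])[C@@H](C)CCC2=1 | intermediate
10 | (4aR,5R,6S,8aS)-5-(hydroxymethyl)-5,6,8a-trimethyloctahydronaphthalen-1(2H)-one | O=C1CCC[C@@H]2[C@](C)(CO)[C@@H](C)CC[C@]12C | intermediate
11 | [(1R,2S,4aS,8aS)-1,2,4a-trimethyl-5-methylidenedecahydronaphthalen-1-yl]methanol | C=C1CCC[C@@H]2[C@](C)(CO)[C@@H](C)CC[C@]12C | intermediate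
12 | methyl 3-bromo-4-hydroxybenzoate | COC(=O)c1ccc(O)c(Br)c1 | starting material
13 | methyl 3-bromo-4-[(2,2-dimethylpropanoyl)oxy]benzoate | COC(=O)c1ccc(OC(=O)C(C)(C)C)c(Br)c1 | intermediate
14 | 5,7-di-tert-butyl-3-phenyl-2-{[(1R,2S,4aS,8aS)-1,2,4a-trimethyl-5-methylidenedecahydronaphthalen-1-yl]methoxy}-2,3-dihydro-1,3-benzoxazole (both epimers at C2 of the heterocycle) | C=C1CCC[C@@H]2[C@](C)(COC3Oc4c(cc(cc4N3c5ccccc5)C(C)(C)C)C(C)(C)C)[C@@H](C)CC[C@]12C | intermediate
15 | methyl 4-[(2,2-dimethylpropanoyl)oxy]-3-{[(1R,2S,4aS,8aR)-1,2,4a-trimethyl-5-methylidenedecahydronaphthalen-1-yl]methyl}benzoate | C=C1CCC[C@@H]2[C@](C)(Cc3cc(C(=O)OC)ccc3OC(=O)C(C)(C)C)[C@@H](C)CC[C@]12C | intermediate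
16 | methyl 4-hydroxy-3-{[(1R,2S,4aS,8aR)-1,2,4a-trimethyl-5-methylidenedecahydronaphthalen-1-yl]methyl}benzoate | C=C1CCC[C@@H]2[C@](C)(Cc3cc(C(=O)OC)ccc3O)[C@@H](C)CC[C@]12C | target

**Step count**

Total step count: 9.
Longest linear sequence: 8 steps (steps 1 to 6, then 8 and 9, from 1 to 16); step 7 is a one-step side branch.

**The three steps most likely to fail**

Step 4 is the least certain. Tiglic aldehyde is a sluggish α,β-disubstituted dienophile, the allylic ketal of 5 may ionise under the boron Lewis acid, and endo/exo and facial control on this diene are untested. The fallback replaces catalyst control with substrate control from a chiral diene; it sets out from 3 and comes back to the route at 8. Corey–Bakshi–Shibata reduction of 3 with BH3·SMe2 and (R)-1-methyl-3,3-diphenyltetrahydro-1H,3H-pyrrolo[1,2-c][1,3,2]oxazaborole gives (S)-2-bromocyclohex-2-en-1-ol F1. Silylation with TBSCl and imidazole gives tert-butyl{[(1S)-2-bromocyclohex-2-en-1-yl]oxy}dimethylsilane F2, and Stille coupling with tributyl(ethenyl)stannane and Pd(PPh3)4 gives tert-butyl{[(1S)-2-ethenylcyclohex-2-en-1-yl]oxy}dimethylsilane F3. The Me2AlCl-promoted Diels–Alder reaction of F3 with 6 (CH2Cl2, −78 °C) should add the dienophile anti to the pseudoaxial silyloxy group with the formyl group endo, giving (1R,2S,5S,8aS)-5-[(tert-butyldimethylsilyl)oxy]-1,2-dimethyl-1,2,3,5,6,7,8,8a-octahydronaphthalene-1-carbaldehyde F4. Bu4NF then gives (1R,2S,5S,8aS)-5-hydroxy-1,2-dimethyl-1,2,3,5,6,7,8,8a-octahydronaphthalene-1-carbaldehyde F5, and MnO2 oxidises the allylic alcohol to the enone 8.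

Step 5 carries three risks: side reactions of the formyl group under dissolving-metal conditions, over-alkylation (O-methylation or a second C-methylation), and the face selectivity of the angular methylation. The fallback builds the angular methyl by cyclopropanation of a silyl enol ether instead of enolate alkylation; it sets out from 8 and comes back at 10. RhCl(PPh3)3-catalysed hydrosilylation of 8 with Et3SiH (1,4 on the enone, 1,2 on the aldehyde) gives triethyl{[(1R,2S,8aR)-1,2-dimethyl-5-[(triethylsilyl)oxy]-1,2,3,4,6,7,8,8a-octahydronaphthalen-1-yl]methoxy}silane F6. Simmons–Smith cyclopropanation (Et2Zn, CH2I2) on the open face, that of the ring-fusion hydrogen, gives the siloxycyclopropane (1R,2S,8aR)-1,2-dimethyl-5-[(triethylsilyl)oxy]-1-{[(triethylsilyl)oxy]methyl}-4a,5-methanodecahydronaphthalene F7. Dilute HCl in aqueous THF opens the cyclopropanol ether to the α-methyl ketone and cleaves the primary silyl ether, giving 10.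

Step 8 joins a radical from a very congested neopentyl alcohol to an ortho-substituted aryl bromide, and the coupling may be slow. The fallback makes the same bond by carbonyl addition and deoxygenation; it sets out from 11, takes its arene from 12, and comes back at 16. Dess–Martin periodinane oxidises 11 to (1R,2S,4aS,8aS)-1,2,4a-trimethyl-5-methylidenedecahydronaphthalene-1-carbaldehyde F8. Separately, 12 is protected with MOMCl and i-Pr2NEt as methyl 3-bromo-4-(methoxymethoxy)benzoate F9. Br/Mg exchange on F9 with iPrMgCl·LiCl (THF, −15 °C) and addition to F8 gives methyl 3-{hydroxy[(1R,2S,4aS,8aS)-1,2,4a-trimethyl-5-methylidenedecahydronaphthalen-1-yl]methyl}-4-(methoxymethoxy)benzoate F10 as both carbinol epimers. NaH, CS2 and MeI give its S-methyl xanthate, methyl 4-(methoxymethoxy)-3-{[(methylsulfanyl)carbonothioyl]oxy[(1R,2S,4aS,8aS)-1,2,4a-trimethyl-5-methylidenedecahydronaphthalen-1-yl]methyl}benzoate F11. Barton–McCombie reduction (Bu3SnH, AIBN, toluene, 90 °C) gives methyl 4-(methoxymethoxy)-3-{[(1R,2S,4aS,8aR)-1,2,4a-trimethyl-5-methylidenedecahydronaphthalen-1-yl]methyl}benzoate F12. ZnBr2 and n-PrSH in CH2Cl2 at 0 °C then remove the methoxymethyl group without protic acid, giving 16.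

**Further compounds**

F1 | step 4 | (S)-2-bromocyclohex-2-en-1-ol | O[C@H]1CCCC=C1Br
F2 | step 4 | tert-butyl{[(1S)-2-bromocyclohex-2-en-1-yl]oxy}dimethylsilane | CC(C)(C)[Si](C)(C)O[C@H]1CCCC=C1Br
F3 | step 4 | tert-butyl{[(1S)-2-ethenylcyclohex-2-en-1-yl]oxy}dimethylsilane | CC(C)(C)[Si](C)(C)O[C@H]1CCCC=C1C=C
F4 | step 4 | (1R,2S,5S,8aS)-5-[(tert-butyldimethylsilyl)oxy]-1,2-dimethyl-1,2,3,5,6,7,8,8a-octahydronaphthalene-1-carbaldehyde | CC(C)(C)[Si](C)(C)O[C@H]1CCC[C@@H]2[C@](C)(C=O)[C@@H](C)CC=C12
F5 | step 4 | (1R,2S,5S,8aS)-5-hydroxy-1,2-dimethyl-1,2,3,5,6,7,8,8a-octahydronaphthalene-1-carbaldehyde | O[C@H]1CCC[C@@H]2[C@](C)(C=O)[C@@H](C)CC=C12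
F6 | step 5 | triethyl{[(1R,2S,8aR)-1,2-dimethyl-5-[(triethylsilyl)oxy]-1,2,3,4,6,7,8,8a-octahydronaphthalen-1-yl]methoxy}silane | CC[Si](CC)(CC)OC1CCC[C@@H]2[C@](C)(CO[Si](CC)(CC)CC)[C@@H](C)CCC2=1
F7 | step 5 | (1R,2S,8aR)-1,2-dimethyl-5-[(triethylsilyl)oxy]-1-{[(triethylsilyl)oxy]methyl}-4a,5-methanodecahydronaphthalene (CH2 bridge cis to the 8a-hydrogen) | CC[Si](CC)(CC)O[C@]12CCC[C@@H]3[C@](C)(CO[Si](CC)(CC)CC)[C@@H](C)CC[C@]13C2
F8 | step 8 | (1R,2S,4aS,8aS)-1,2,4a-trimethyl-5-methylidenedecahydronaphthalene-1-carbaldehyde | C=C1CCC[C@@H]2[C@](C)(C=O)[C@@H](C)CC[C@]12C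
F9 | step 8 | methyl 3-bromo-4-(methoxymethoxy)benzoate | COCOc1ccc(C(=O)OC)cc1Br
F10 | step 8 | methyl 3-{hydroxy[(1R,2S,4aS,8aS)-1,2,4a-trimethyl-5-methylidenedecahydronaphthalen-1-yl]methyl}-4-(methoxymethoxy)benzoate (both carbinol epimers) | C=C1CCC[C@@H]2[C@](C)(C(O)c3cc(C(=O)OC)ccc3OCOC)[C@@H](C)CC[C@]12C
F11 | step 8 | methyl 4-(methoxymethoxy)-3-{[(methylsulfanyl)carbonothioyl]oxy[(1R,2S,4aS,8aS)-1,2,4a-trimethyl-5-methylidenedecahydronaphthalen-1-yl]methyl}benzoate (both epimers) | C=C1CCC[C@@H]2[C@](C)(C(OC(=S)SC)c3cc(C(=O)OC)ccc3OCOC)[C@@H](C)CC[C@]12C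
F12 | step 8 | methyl 4-(methoxymethoxy)-3-{[(1R,2S,4aS,8aR)-1,2,4a-trimethyl-5-methylidenedecahydronaphthalen-1-yl]methyl}benzoate | C=C1CCC[C@@H]2[C@](C)(Cc3cc(C(=O)OC)ccc3OCOC)[C@@H](C)CC[C@]12C
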